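**Retrosynthetic overview**

- The target is (13R)-13-hydroxylabda-7,14-dien-6α-yl butanoate. Late cuts: the ester C–O bond; the 6α-oxygen/Δ7 array, traced to a 6α,7α-epoxide of a Δ6 alkene with H-8α; and C11–C12, traced to a C11 sulfone plus (S)-2-methyl-2-vinyloxirane (C12–C16, brings C13).
- The feature the strategy rests on: ring B (C5–C10) is a cyclohexene-type ring with contiguous stereocentres C5, C10 (quaternary, C20) and C9 (C11 chain) plus the C8 methyl. It is the adduct of a deca-1,7,9-triene whose tether C1–C4 becomes ring A.
- Key disconnection: C5–C10 and C8–C9 by an enantioselective intramolecular Diels–Alder reaction of trienal 11. Rings A and B form together in that one step; no ring is made before or after it.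
- Trienal 11 comes from nitrile alkylation (quaternary C4), Horner–Wadsworth–Emmons olefination ((E)-C9=C10) and iodo-olefination/Suzuki coupling ((E,E)-diene).

Key step: step 7

Remark: labdane numbering is used throughout (ring A C1–C5/C10, ring B C5–C10, chain C11–C16, C17 on C8, C18/C19 on C4, C20 on C10); α is the face of H-5, β the face of C20.

**Route**

Step 1
Reactants: 1 isobutyronitrile; 2 2-(3-chloropropyl)-2-methyl-1,3-dioxolane
Product: 4 2,2-dimethyl-6-oxoheptanenitrile, via ketal nitrile 3 (not isolated)
Conditions: LiN(iPr)2, THF, −78 °C; 2, NaI (10 mol%), DMPU, −78 °C to rt; then 2 M aq HCl, THF, rt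
Reagents that add atoms: water, O
Why: SN2 alkylation of the lithiated nitrile builds the quaternary C4 with its two methyl groups, and the dioxolane that masked the ketone during the alkylation is hydrolysed in the acidic work-up (acetal hydrolysis).

Step 2
Reactants: 4 2,2-dimethyl-6-oxoheptanenitrile; 5 triethyl phosphonoacetate
Product: 6 ethyl (2E)-7-cyano-3,7-dimethyloct-2-enoate
Conditions: NaH, THF, 0 to 50 °C; minor (Z)-isomer removed by chromatography
Reagents that add atoms: none
Why: Horner–Wadsworth–Emmons olefination of the methyl ketone should give mainly the (E)-enoate (the future C9=C10), and the nitrile, which has no α-hydrogen, is inert to the phosphonate anion.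

Step 3
Reactants: 6 ethyl (2E)-7-cyano-3,7-dimethyloct-2-enoate
Product: 7 (6E)-8-hydroxy-2,2,6-trimethyloct-6-enal
Conditions: iBu2AlH (3.5 equiv), CH2Cl2, −78 to 0 °C; aq KNaC4H4O6, then pH 4 acetate buffer
Reagents that add atoms: water, O
Why: iBu2AlH reduces the conjugated ester 1,2 to the allylic alcohol and stops at the aluminium aldimine of the tertiary nitrile, which the mildly acidic work-up hydrolyses to the neopentyl aldehyde without touching the alkene geometry.

Step 4
Reactants: 7 (6E)-8-hydroxy-2,2,6-trimethyloct-6-enal
Product: 8 (2E,8E)-9-iodo-3,7,7-trimethylnona-2,8-dien-1-ol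
Conditions: CrCl2 (6 equiv), CHI3 (2 equiv), THF/1,4-dioxane, 0 °C to rt
Reagents that add atoms: iodoform, IC(I)I
Why: Takai–Utimoto iodo-olefination of the non-enolisable, α-quaternary aldehyde should give the (E)-vinyl iodide through the geminal dichromium reagent, and the free allylic alcohol is tolerated.

Step 5
Reactants: 8 (2E,8E)-9-iodo-3,7,7-trimethylnona-2,8-dien-1-ol; 9 (E)-prop-1-enylboronic acid
Product: 10 (2E,8E,10E)-3,7,7-trimethyldodeca-2,8,10-trien-1-ol
Conditions: Pd(PPh3)4 (5 mol%), K3PO4, THF/H2O, 50 °C
Reagents that add atoms: none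
Why: Suzuki–Miyaura coupling proceeds with retention of both alkene geometries and so delivers the (E,E)-diene in defined form.

Step 6
Reactants: 10 (2E,8E,10E)-3,7,7-trimethyldodeca-2,8,10-trien-1-ol
Product: 11 (2E,8E,10E)-3,7,7-trimethyldodeca-2,8,10-trienal
Conditions: MnO2 (activated, excess), CH2Cl2, rt
Reagents that add atoms: none
Why: MnO2 oxidises the allylic alcohol to the enal without E/Z isomerisation and leaves the unactivated diene untouched.

Step 7
Reactants: 11 (2E,8E,10E)-3,7,7-trimethyldodeca-2,8,10-trienal
Product: 12 trans-fused 4,4,8β,10β-tetramethyl-Δ6-octalin-9β-carbaldehyde (H-5α, H-8α, H-9α; aldehyde carbon = C11)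
Conditions: (R)-3,3-diphenyl-1-(o-tolyl)tetrahydro-1H,3H-pyrrolo[1,2-c][1,3,2]oxazaborole (20 mol%), AlBr3 (16 mol%), CH2Cl2, −40 to −20 °C
Reagents that add atoms: none
Why: Proposed new method: the AlBr3-activated oxazaborolidine acts as a cationic boron Lewis acid that binds the formyl oxygen of the s-trans (E)-enal, and the tethered (E,E)-diene then adds in a concerted asynchronous [4+2] cycloaddition that forms C8–C9 and C5–C10; the closest known reaction type is the chiral-Lewis-acid-catalysed intramolecular Diels–Alder reaction of terminally activated deca-2,7,9-trienals, which has not been shown for a β,β-disubstituted enal whose β-carbon becomes a quaternary centre. Ring B (C5–C10) is closed as the six-membered cycloaddition ring and ring A (C1–C5, C10) as the six-membered ring spanned by the tether C1–C4 in fused mode, the tether joining diene terminus C5 to dienophile carbon C10. The carbonyl-endo transition state, which Lewis-acid complexation favours, places H-5 anti to C20 (trans fusion); the (E)-enal geometry fixes C11 cis to C20 (C9 relative to C10) and the (E,E)-diene geometry fixes H-8 cis to H-5 (C8), so the four relative configurations follow from alkene geometry and the endo mode. The absolute configuration is set by the catalyst, which has to leave the Si face of the enal α-carbon C9 open; on the accepted model for enal complexes of such oxazaborolidinium ions (formyl C–H···O contact, enal stacked on the neighbouring phenyl group) the (R)-prolinol-derived catalyst should do this, and the sense is to be confirmed on the first run, the antipodal catalyst being equally available. The step needs endo over exo selectivity and enough dienophile reactivity at low temperature; the gem-dimethyl group at C4 (reactive-rotamer effect) and the strong cationic activation are relied on for both, against the C19/C20 syn-diaxial contact that develops in the chair-like tether.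

Step 8
Reactants: 12 trans-fused 4,4,8β,10β-tetramethyl-Δ6-octalin-9β-carbaldehyde
Product: 13 the corresponding 9β-hydroxymethyl octalin (C11 alcohol; H-5α, H-8α, H-9α)
Conditions: NaBH4, MeOH, 0 °C
Reagents that add atoms: none
Why: Hydride reduction of the aldehyde at low temperature removes the epimerisable formyl group before C9 can equilibrate; no stereocentre is formed.

Step 9
Reactants: 13 C11 alcohol
Product: 14 the corresponding 9β-iodomethyl octalin (C11 iodide)
Conditions: I2, PPh3, imidazole, CH2Cl2, 0 °C to rt
Reagents that add atoms: iodine, II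
Why: Appel-type iodination goes by SN2 displacement of the alkoxyphosphonium at the primary C11, so no ring stereocentre is involved and no cationic rearrangement is expected.

Step 10
Reactants: 14 C11 iodide
Product: 15 the corresponding 9β-(phenylsulfonylmethyl) octalin (C11 phenyl sulfone)
Conditions: PhSO2Na, Bu4NI (cat.), DMF, 80 °C
Reagents that add atoms: sodium benzenesulfinate, [Na+].[O-]S(=O)c1ccccc1
Why: S-Alkylation of the sulfinate (SN2) at the β-branched primary iodide installs the group that makes C11 a carbanion equivalent.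

Step 11
Reactants: 16 (S)-2-methylglycidol
Product: 17 (R)-2-methyloxirane-2-carbaldehyde
Conditions: (COCl)2, DMSO, CH2Cl2, −78 °C; Et3N, −78 to 0 °C; careful distillation
Reagents that add atoms: none
Why: Swern oxidation under basic conditions spares the acid-sensitive oxirane, and the quaternary α-carbon cannot enolise, so the stereocentre is kept (the descriptor changes only through priorities).

Step 12
Reactants: 17 (R)-2-methyloxirane-2-carbaldehyde
Product: 18 (S)-2-methyl-2-vinyloxirane
Conditions: Ph3PCH3Br, NaNH2, THF, rt; then 17, −78 °C to rt; 18 co-distilled with THF and used as a titrated solution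
Reagents that add atoms: methyltriphenylphosphonium bromide, C[P+](c1ccccc1)(c1ccccc1)c1ccccc1.[Br-]
Why: Wittig methylenation of the aldehyde is much faster than attack of the ylide on the oxirane, and the volatile epoxide is handled as a THF solution, the solvent of the next step.

Step 13
Reactants: 15 C11 phenyl sulfone; 18 (S)-2-methyl-2-vinyloxirane
Product: 19 (13R)-11-(phenylsulfonyl)labda-6,14-dien-13-ol with H-8α (17-methyl β), mixture of C11 epimers
Conditions: n-BuLi, THF, −78 °C; DMPU, then 18 (THF solution), −78 °C to rt; aq NH4Cl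
Reagents that add atoms: none
Why: The α-sulfonyl carbanion opens the epoxide by SN2 attack at its unsubstituted CH2 (C12), so the C13 stereocentre from the chiral pool is not touched and becomes 13R; the new C11 centre is removed in the next step.

Step 14
Reactants: 19 hydroxy sulfone
Product: 20 (13R)-labda-6,14-dien-13-ol with H-8α (17-methyl β)
Conditions: sodium amalgam (6% Na in Hg), Na2HPO4, MeOH/THF, −20 to 0 °C
Reagents that add atoms: none
Why: Reductive desulfonylation by electron transfer replaces the sulfonyl group by hydrogen; the γ-oxygen cannot eliminate and the isolated alkenes and the tertiary allylic alcohol are not reduced.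

Step 15
Reactants: 20 (13R)-labda-6,14-dien-13-ol with H-8α
Product: 21 (13R)-6α,7α-epoxylabd-14-en-13-ol with H-8α
Conditions: mCPBA (1.05 equiv), NaHCO3, CH2Cl2, 0 °C
Reagents that add atoms: mCPBA, OOC(=O)c1cccc(Cl)c1
Why: Prilezhaev epoxidation picks the cis-disubstituted ring alkene over the monosubstituted vinyl group, and attacks the α face because the β face is screened by the three axial or pseudoaxial methyl groups C17, C19 and C20, which sets C6 and C7.

Step 16
Reactants: 21 (13R)-6α,7α-epoxylabd-14-en-13-ol
Product: 22 (13R)-labda-7,14-diene-6α,13-diol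
Conditions: LiNEt2 (from Et2NH and n-BuLi, excess), Et2O/hexane, 0 °C to reflux; aq NH4Cl
Reagents that add atoms: none
Why: Base-induced epoxide to allylic alcohol isomerisation through a lithium-bridged syn transition state should remove H-8α, the peripheral hydrogen cis to the oxirane, and cleave C7–O. This gives the 6α-alkoxide with retention at C6 and the C7=C8 alkene, erasing C8 and relieving the C17/C20 syn-diaxial strain; H-5α, also cis, is a ring-fusion hydrogen flanked by the quaternary C4 and C10.

Step 17
Reactants: 22 (13R)-labda-7,14-diene-6α,13-diol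
Product: 23 (13R)-13-hydroxylabda-7,14-dien-6α-yl butanoate (target)
Conditions: (PrCO)2O (1.5 equiv), DMAP (cat.), Et3N, CH2Cl2, rt
Reagents that add atoms: butyric anhydride, CCCC(=O)OC(=O)CCC
Why: DMAP-catalysed acylation esterifies the secondary allylic 6α-hydroxyl, while the tertiary C13 hydroxyl is too hindered to react under these conditions.

**Compound list**

1 | isobutyronitrile | CC(C)C#N | starting material
2 | 2-(3-chloropropyl)-2-methyl-1,3-dioxolane | CC1(CCCCl)OCCO1 | starting material
3 | 2,2-dimethyl-5-(2-methyl-1,3-dioxolan-2-yl)pentanenitrile (ketal nitrile) | CC1(CCCC(C)(C)C#N)OCCO1 | intermediate (not isolated)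
4 | 2,2-dimethyl-6-oxoheptanenitrile | CC(=O)CCCC(C)(C)C#N | intermediate
5 | triethyl phosphonoacetate | CCOC(=O)CP(=O)(OCC)OCC | starting material
6 | ethyl (2E)-7-cyano-3,7-dimethyloct-2-enoate | CCOC(=O)/C=C(\C)CCCC(C)(C)C#N | intermediate
7 | (6E)-8-hydroxy-2,2,6-trimethyloct-6-enal | O=CC(C)(C)CCC/C(C)=C/CO | intermediate
8 | (2E,8E)-9-iodo-3,7,7-trimethylnona-2,8-dien-1-ol | OC/C=C(\C)CCCC(C)(C)/C=C/I | intermediate
9 | (E)-prop-1-enylboronic acid | C/C=C/B(O)O | starting material
10 | (2E,8E,10E)-3,7,7-trimethyldodeca-2,8,10-trien-1-ol | OC/C=C(\C)CCCC(C)(C)/C=C/C=C/C | intermediate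
11 | (2E,8E,10E)-3,7,7-trimethyldodeca-2,8,10-trienal | O=C/C=C(\C)CCCC(C)(C)/C=C/C=C/C | intermediate
12 | trans-fused 4,4,8β,10β-tetramethyl-Δ6-octalin-9β-carbaldehyde (H-5α, H-8α, H-9α) | O=C[C@H]1[C@@H](C)C=C[C@H]2C(C)(C)CCC[C@]12C | intermediate
13 | corresponding 9β-hydroxymethyl octalin (C11 alcohol) | OC[C@H]1[C@@H](C)C=C[C@H]2C(C)(C)CCC[C@]12C | intermediate
14 | corresponding 9β-iodomethyl octalin (C11 iodide) | IC[C@H]1[C@@H](C)C=C[C@H]2C(C)(C)CCC[C@]12C | intermediate
15 | corresponding 9β-(phenylsulfonylmethyl) octalin (C11 sulfone) | O=S(=O)(C[C@H]1[C@@H](C)C=C[C@H]2C(C)(C)CCC[C@]12C)c1ccccc1 | intermediate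
16 | (S)-2-methylglycidol | OC[C@@]1(C)CO1 | starting material
17 | (R)-2-methyloxirane-2-carbaldehyde | O=C[C@@]1(C)CO1 | intermediate
18 | (S)-2-methyl-2-vinyloxirane | C=C[C@@]1(C)CO1 | intermediate
19 | (13R)-11-(phenylsulfonyl)labda-6,14-dien-13-ol with H-8α, C11 epimers | C=C[C@](C)(O)CC([C@H]1[C@@H](C)C=C[C@H]2C(C)(C)CCC[C@]12C)S(=O)(=O)c1ccccc1 | intermediate
20 | (13R)-labda-6,14-dien-13-ol with H-8α (17-methyl β) | C=C[C@](C)(O)CC[C@H]1[C@@H](C)C=C[C@H]2C(C)(C)CCC[C@]12C | intermediate
21 | (13R)-6α,7α-epoxylabd-14-en-13-ol with H-8α | C=C[C@](C)(O)CC[C@H]1[C@@H](C)[C@@H]3O[C@@H]3[C@H]2C(C)(C)CCC[C@]12C | intermediate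
22 | (13R)-labda-7,14-diene-6α,13-diol | C=C[C@](C)(O)CC[C@H]1C(C)=C[C@H](O)[C@H]2C(C)(C)CCC[C@]12C | intermediate
23 | (13R)-13-hydroxylabda-7,14-dien-6α-yl butanoate | C=C[C@](C)(O)CC[C@H]1C(C)=C[C@H](OC(=O)CCC)[C@H]2C(C)(C)CCC[C@]12C | target

**Step count**

Total: 17 steps. Longest linear sequence: 15 steps (steps 1–10 and 13–17); steps 11–12 make epoxide 18.

**Steps most likely to fail**

Step 7 (Proposed new method). What may go wrong:
- the β,β-disubstituted enal may be too unreactive at the temperatures where the chiral catalyst discriminates;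
- the Lewis acid may isomerise the enal geometry;
- the exo (cis-fused) mode may leak through because of the developing C19/C20 contact;
- facial selectivity may be low.

Fallback with known chemistry, setting out from 11 and coming back at 13: the cycloaddition is run with stoichiometric achiral Me2AlCl in CH2Cl2 (−40 °C to rt), which should give the trans-fused adduct as the racemate, that is 12 together with the enantiomeric aldehyde F1. NaBH4 reduction gives 13 together with the enantiomeric alcohol F2. Esterification with (S)-O-methylmandelic acid (DCC, DMAP, CH2Cl2) gives the (S)-O-methylmandelate of 13 F3 and the (S)-O-methylmandelate of the enantiomeric alcohol F4, which are separated by chromatography or crystallisation. Hydrolysis of the former with LiOH in THF/H2O returns 13 as a single enantiomer.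

Step 16. What may go wrong: both hydrogens cis to the oxirane are tertiary, so H-5α may be removed instead of H-8α (Δ5 7α-ol), or the oxirane may be α-lithiated and collapse to a ketone. H-5α is the better aligned of the two; the route relies on its shielding and on strain relief at C8.

Fallback, setting out from 15 and coming back at 22:
- OsO4 (cat.)/NMO in acetone/H2O dihydroxylates the α face to the 6α,7α-diol sulfone F5.
- Bu2SnO (toluene, reflux) then TBSCl silylates the equatorial 6α-oxygen to the 6α-silyloxy 7α-ol sulfone F6.
- Burgess reagent (benzene, 50 °C) dehydrates the axial 7α-hydroxyl by syn elimination; the only cis β-hydrogen is H-8α, since H-6 is β, so the 6α-silyloxy Δ7 sulfone F7 should form.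
- The chemistry of steps 13 and 14 (n-BuLi, then 18; sodium amalgam) gives the silyloxy hydroxy sulfone F8 and then the 6α-silyloxy dienol F9.
- Bu4NF in THF gives 22.

Step 13. What may go wrong: the hindered secondary α-sulfonyl carbanion may attack the epoxide CH2 next to a quaternary carbon too slowly, so that SN2′ opening at the vinyl terminus or base-induced decomposition of the epoxide competes.

Fallback, setting out from 14 (with 16) and coming back at 20:
- 16 is silylated (TBSCl, imidazole) to the silyl ether of (S)-2-methylglycidol F10.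
- 14 is converted with t-BuLi and then MgBr2·OEt2 into the Grignard reagent, which opens F10 at its CH2 under CuI catalysis (THF, −40 to 0 °C) to give the C14 silyloxy tertiary alcohol F11.
- Bu4NF gives the 13,14-diol F12.
- SO3·pyridine/DMSO/iPr2NEt oxidises the primary hydroxyl to the α-hydroxy aldehyde F13.
- Ph3P=CH2 (excess, THF) methylenates it to 20.

Further compounds
F1 | step 7 | enantiomer of aldehyde 12 | O=C[C@@H]1[C@H](C)C=C[C@@H]2C(C)(C)CCC[C@@]12C
F2 | step 7 | enantiomer of alcohol 13 | OC[C@@H]1[C@H](C)C=C[C@@H]2C(C)(C)CCC[C@@]12C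
F3 | step 7 | (S)-O-methylmandelate of 13 | CO[C@H](C(=O)OC[C@H]1[C@@H](C)C=C[C@H]2C(C)(C)CCC[C@]12C)c1ccccc1
F4 | step 7 | (S)-O-methylmandelate of the enantiomeric alcohol | CO[C@H](C(=O)OC[C@@H]1[C@H](C)C=C[C@@H]2C(C)(C)CCC[C@@]12C)c1ccccc1
F5 | step 16 | 6α,7α-diol of sulfone 15 | O=S(=O)(C[C@H]1[C@@H](C)[C@H](O)[C@H](O)[C@H]2C(C)(C)CCC[C@]12C)c1ccccc1
F6 | step 16 | 6α-(tert-butyldimethylsilyloxy) 7α-ol sulfone | O=S(=O)(C[C@H]1[C@@H](C)[C@H](O)[C@H](O[Si](C)(C)C(C)(C)C)[C@H]2C(C)(C)CCC[C@]12C)c1ccccc1
F7 | step 16 | 6α-(tert-butyldimethylsilyloxy) Δ7 C11 sulfone | O=S(=O)(C[C@H]1C(C)=C[C@H](O[Si](C)(C)C(C)(C)C)[C@H]2C(C)(C)CCC[C@]12C)c1ccccc1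
F8 | step 16 | (13R)-6α-(tert-butyldimethylsilyloxy)-11-(phenylsulfonyl)labda-7,14-dien-13-ol, C11 epimers | C=C[C@](C)(O)CC([C@H]1C(C)=C[C@H](O[Si](C)(C)C(C)(C)C)[C@H]2C(C)(C)CCC[C@]12C)S(=O)(=O)c1ccccc1
F9 | step 16 | (13R)-6α-(tert-butyldimethylsilyloxy)labda-7,14-dien-13-ol | C=C[C@](C)(O)CC[C@H]1C(C)=C[C@H](O[Si](C)(C)C(C)(C)C)[C@H]2C(C)(C)CCC[C@]12C
F10 | step 13 | tert-butyldimethylsilyl ether of (S)-2-methylglycidol | CC(C)(C)[Si](C)(C)OC[C@@]1(C)CO1
F11 | step 13 | C14 silyloxy tertiary alcohol (15-nor chain, H-8α, Δ6) | CC(C)(C)[Si](C)(C)OC[C@](C)(O)CC[C@H]1[C@@H](C)C=C[C@H]2C(C)(C)CCC[C@]12C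
F12 | step 13 | corresponding 13,14-diol | OC[C@](C)(O)CC[C@H]1[C@@H](C)C=C[C@H]2C(C)(C)CCC[C@]12C
F13 | step 13 | corresponding 13-hydroxy 14-aldehyde | O=C[C@](C)(O)CC[C@H]1[C@@H](C)C=C[C@H]2C(C)(C)CCC[C@]12C
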